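**Retrosynthetic overview**
1. C-2 is set first, in an open chain: the C2–C3 bond is cut to ketene dithioacetal 1 (used as enol silane 2) and aldehyde 3 (ring B bought in); an asymmetric Mukaiyama aldol gives, via silyl ether 4, hydroxy ketone 5.
2. C-5 to C-8, with the methoxy and prenyl groups already in place, is enol ether 9, made from methyl acetoacetate 6 and prenyl bromide 7 via keto ester 8.
3. Key disconnection (three bonds, two rings, one flask): O1–C8a, C8–C8a and C4a–C5, i.e. 5 plus the lithium dienolate 10 of 9; the two SMe groups and the ester OMe are the leaving groups.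
4. Ring order: ring C first (the alkoxide displaces one SMe, giving 11), then ring A (the dienolate displaces the second SMe to give 12, which closes by anionic 6π/Dieckmann cyclisation and aromatises to 13).
5. 14 comes from 13 by Si–O cleavage; no step after the aldol makes or breaks a bond at C-2.

Assumption: 1, 3, 6 and 7 are bought; the (S)-BINOL titanium catalyst is taken to deliver 2 to the Si face of 3 as with other aryl aldehydes (if the first run shows the opposite sense, (R)-BINOL is used and nothing else changes).

**Route**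

Step 1
Reactants: 1 4,4-bis(methylsulfanyl)but-3-en-2-one
Product: 2 [(4,4-bis(methylsulfanyl)buta-1,3-dien-2-yl)oxy]trimethylsilane
Conditions: Me3SiOTf, Et3N, Et2O, 0 °C
Reagents that add atoms: trimethylsilyl trifluoromethanesulfonate, C[Si](C)(C)OS(=O)(=O)C(F)(F)F
Why: Silyl enol ether formation by soft enolisation; the methyl group is the only enolisable position of 1, so a single 2-silyloxydiene results.

Step 2
Reactants: 2 [(4,4-bis(methylsulfanyl)buta-1,3-dien-2-yl)oxy]trimethylsilane; 3 4-[(tert-butyldimethylsilyl)oxy]benzaldehyde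
Product: 5 (5S)-5-{4-[(tert-butyldimethylsilyl)oxy]phenyl}-5-hydroxy-1,1-bis(methylsulfanyl)pent-1-en-3-one, via trimethylsilyl ether 4 (not isolated)
Conditions: Ti(OiPr)4 (10 mol %), (S)-BINOL (20 mol %), 4 Å MS, Et2O, −20 °C; then 1 M HCl, THF, 0 °C, 10 min
Reagents that add atoms: none
Why: Catalytic asymmetric Mukaiyama aldol addition (BINOL–titanium catalysis of the kind used for Danishefsky-type 2-silyloxydienes), in which the CH2 terminus of 2 adds to the Si face of 3 and sets C-2 as (S), silicon moves to the new oxygen (4), and brief cold dilute acid removes only that Me3Si group while the aryl TBS ether and the ketene dithioacetal stay.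

Step 3
Reactants: 6 methyl 3-oxobutanoate; 7 1-bromo-3-methylbut-2-ene
Product: 8 methyl 2-acetyl-5-methylhex-4-enoate
Conditions: K2CO3, acetone, reflux (6 in 1.5-fold excess)
Reagents that add atoms: none
Why: Acetoacetic ester C-alkylation with a reactive allylic bromide; the excess of 6 suppresses double alkylation.

Step 4
Reactants: 8 methyl 2-acetyl-5-methylhex-4-enoate
Product: 9 methyl (2E)-3-methoxy-2-(3-methylbut-2-en-1-yl)but-2-enoate
Conditions: NaH, THF–DMPU, 0 °C; then Me2SO4, 0 °C → rt
Reagents that add atoms: dimethyl sulfate, COS(=O)(=O)OC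
Why: O-alkylation of a β-keto ester enolate (enol ether formation): with a hard methylating agent and a dissociated sodium enolate in a dipolar aprotic medium, oxygen is methylated in preference to the already substituted α-carbon, giving the β-methoxy acrylate (some (2Z)-isomer may form and is expected to feed the same dienolate in step 5).

Step 5
Reactants: 5 (5S)-5-{4-[(tert-butyldimethylsilyl)oxy]phenyl}-5-hydroxy-1,1-bis(methylsulfanyl)pent-1-en-3-one; 9 methyl (2E)-3-methoxy-2-(3-methylbut-2-en-1-yl)but-2-enoate
Product: 13 (2S)-2-{4-[(tert-butyldimethylsilyl)oxy]phenyl}-5-hydroxy-7-methoxy-6-(3-methylbut-2-en-1-yl)-2,3-dihydro-4H-chromen-4-one, via lithium dienolate 10 (not isolated), via methylsulfanyl dihydropyranone 11 (not isolated), via pyranyl methoxybutenoate 12 (not isolated)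
Conditions: 9 (3.2 equiv), LiN(iPr)2 (3.1 equiv), THF, −78 °C; then 5 (1.0 equiv), −78 → −10 °C; AcOH quench at −20 °C
Reagents that add atoms: none
Why: Proposed new method: the first equivalent of dienolate 10 only deprotonates the hydroxyl of 5, and the lithium alkoxide closes ring C by 6-endo addition–elimination at the bis(methylsulfanyl) carbon (vinylic substitution, loss of LiSMe) to give the neutral dihydropyranone 11; a second equivalent of 10 attacks the same carbon through its terminal CH2 (its α-carbon is fully substituted) and expels the second MeS− to give 12, whose doubly vinylogous CH2 is deprotonated to a trienolate that closes C4a–C5 onto the ester (oxyanion-accelerated 6π electrocyclisation, equivalent to a vinylogous Dieckmann condensation), loses methoxide and tautomerises to the chelated phenolate of 13; C-2 is carried over unchanged from 5 because no bond to it is touched and the cold, short reaction with an acidic quench is meant to avoid retro-oxa-Michael opening; the closest known reaction types are the Michael–Dieckmann (Michael–Claisen) arene annulation of 3-alkoxycrotonate dienolates and the Junjappa–Ila use of α-oxo ketene dithioacetals as 1,3-dielectrophiles with SMe as leaving group.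

Step 6
Reactants: 13 (2S)-2-{4-[(tert-butyldimethylsilyl)oxy]phenyl}-5-hydroxy-7-methoxy-6-(3-methylbut-2-en-1-yl)-2,3-dihydro-4H-chromen-4-one
Product: 14 (2S)-5-hydroxy-2-(4-hydroxyphenyl)-7-methoxy-6-(3-methylbut-2-en-1-yl)-2,3-dihydro-4H-chromen-4-one
Conditions: Bu4NF (1.2 equiv), AcOH (1.5 equiv), THF, 0 °C
Reagents that add atoms: none
Why: Fluoride-mediated desilylation of the aryl silyl ether, buffered with AcOH so that no phenoxide or enolate forms and C-2 cannot racemise through ring opening; the prenyl group and the chelated 5-OH are inert.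

**Compound list**
1 | 4,4-bis(methylsulfanyl)but-3-en-2-one | CC(=O)C=C(SC)SC | starting material
2 | [(4,4-bis(methylsulfanyl)buta-1,3-dien-2-yl)oxy]trimethylsilane | C=C(O[Si](C)(C)C)C=C(SC)SC | intermediate
3 | 4-[(tert-butyldimethylsilyl)oxy]benzaldehyde | O=Cc1ccc(O[Si](C)(C)C(C)(C)C)cc1 | starting material
4 | (5S)-5-{4-[(tert-butyldimethylsilyl)oxy]phenyl}-1,1-bis(methylsulfanyl)-5-[(trimethylsilyl)oxy]pent-1-en-3-one | CSC(SC)=CC(=O)C[C@@H](c1ccc(O[Si](C)(C)C(C)(C)C)cc1)O[Si](C)(C)C | intermediate
5 | (5S)-5-{4-[(tert-butyldimethylsilyl)oxy]phenyl}-5-hydroxy-1,1-bis(methylsulfanyl)pent-1-en-3-one | CSC(SC)=CC(=O)C[C@@H](c1ccc(O[Si](C)(C)C(C)(C)C)cc1)O | intermediate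
6 | methyl 3-oxobutanoate (methyl acetoacetate) | CC(=O)CC(=O)OC | starting material
7 | 1-bromo-3-methylbut-2-ene (prenyl bromide) | CC(C)=CCBr | starting material
8 | methyl 2-acetyl-5-methylhex-4-enoate | CC(=O)C(CC=C(C)C)C(=O)OC | intermediate
9 | methyl (2E)-3-methoxy-2-(3-methylbut-2-en-1-yl)but-2-enoate | CO/C(C)=C(\CC=C(C)C)C(=O)OC | intermediate
10 | lithium 1,3-dimethoxy-2-(3-methylbut-2-en-1-yl)buta-1,3-dien-1-olate | [Li+].[O-]C(OC)=C(CC=C(C)C)C(OC)=C | intermediate
11 | (2S)-2-{4-[(tert-butyldimethylsilyl)oxy]phenyl}-6-(methylsulfanyl)-2,3-dihydro-4H-pyran-4-one | CSC1=CC(=O)C[C@@H](c2ccc(O[Si](C)(C)C(C)(C)C)cc2)O1 | intermediate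
12 | methyl (2E)-4-[(2S)-2-{4-[(tert-butyldimethylsilyl)oxy]phenyl}-4-oxo-3,4-dihydro-2H-pyran-6-yl]-3-methoxy-2-(3-methylbut-2-en-1-yl)but-2-enoate | CO/C(CC1=CC(=O)C[C@@H](c2ccc(O[Si](C)(C)C(C)(C)C)cc2)O1)=C(\CC=C(C)C)C(=O)OC | intermediate
13 | (2S)-2-{4-[(tert-butyldimethylsilyl)oxy]phenyl}-5-hydroxy-7-methoxy-6-(3-methylbut-2-en-1-yl)-2,3-dihydro-4H-chromen-4-one | COc1cc2c(c(O)c1CC=C(C)C)C(=O)C[C@@H](c1ccc(O[Si](C)(C)C(C)(C)C)cc1)O2 | intermediate
14 | (2S)-5-hydroxy-2-(4-hydroxyphenyl)-7-methoxy-6-(3-methylbut-2-en-1-yl)-2,3-dihydro-4H-chromen-4-one | COc1cc2c(c(O)c1CC=C(C)C)C(=O)C[C@@H](c1ccc(O)cc1)O2 | target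

**Step count and weak points**
Total steps: 6. Longest linear sequence: 4 steps (1 → 2 → 5 → 13 → 14); the branch 6 + 7 → 8 → 9 (2 steps) joins at step 5.

Most likely to fail, in order:

Step 5 (the double annulation). The risks are retro-aldol of the lithium alkoxide of 5 before ring C closes, deprotonation at C-3 with ring opening, attack of the dienolate before ring C has formed (which would leave SMe on the arene), and a slow final closure that exposes 13 to base. The fallback keeps both ring closures in one flask but makes the carbon–carbon bond under Lewis acid instead of strong base; it sets out from 5 and 9 and comes back at 13. 9 is first converted (LiN(iPr)2, Me3SiCl, THF, −78 °C) into the silyl ketene acetal [(1,3-dimethoxy-2-(3-methylbut-2-en-1-yl)buta-1,3-dien-1-yl)oxy]trimethylsilane F1. 5 and F1 (2.5 equiv) are then treated with Me3SiOTf (0.2 equiv) in CH2Cl2 at −78 → −30 °C. F1 silylates the hydroxyl (giving 4), the silylated carbonyl makes the dithioacetal carbon cationic, and the C-2 oxygen closes ring C with loss of MeSSiMe3 (11). A second F1 adds through its CH2 terminus at the same carbon and expels the second MeSSiMe3 (12, a vinylogous Mukaiyama addition–elimination). 1,8-Diazabicyclo[5.4.0]undec-7-ene is then added to the same flask at 0 °C to close ring A, which rejoins the route at 13. No free alkoxide or lithium base meets C-2, and 11 or 12 can be isolated to locate a failure.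

Step 2 (asymmetric aldol). The sulfur-substituted enol silane is a new substrate for the titanium catalyst, so rate and ee are uncertain, and the acid work-up must not cyclise the product. The fallback sets out from 1 and 3 and comes back at 5: the lithium enolate of 1 (LiN(iPr)2, THF, −78 °C) adds to 3 to give the racemic aldol rac-5-{4-[(tert-butyldimethylsilyl)oxy]phenyl}-5-hydroxy-1,1-bis(methylsulfanyl)pent-1-en-3-one F2, and preparative HPLC on a cellulose tris(3,5-dimethylphenylcarbamate) phase delivers the (S)-enantiomer, which is 5.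

Step 4 (O- versus C-methylation, and E/Z ratio). The fallback sets out from 8 and comes back at 9: ketalisation with HC(OMe)3 in MeOH with catalytic pyridinium p-toluenesulfonate gives methyl 3,3-dimethoxy-2-(3-methylbut-2-en-1-yl)butanoate F3, and heating F3 with the same catalyst while MeOH distils off gives 9 by elimination, with no C-methylation possible.

**Further compounds**
F1 | step 5 | [(1,3-dimethoxy-2-(3-methylbut-2-en-1-yl)buta-1,3-dien-1-yl)oxy]trimethylsilane | COC(=C)C(CC=C(C)C)=C(OC)O[Si](C)(C)C
F2 | step 2 | rac-5-{4-[(tert-butyldimethylsilyl)oxy]phenyl}-5-hydroxy-1,1-bis(methylsulfanyl)pent-1-en-3-one | CSC(SC)=CC(=O)CC(O)c1ccc(O[Si](C)(C)C(C)(C)C)cc1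
F3 | step 4 | methyl 3,3-dimethoxy-2-(3-methylbut-2-en-1-yl)butanoate | COC(C)(OC)C(CC=C(C)C)C(=O)OC
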